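Retrosynthetic overview
- Last disconnection: the two aryl O–CH3 bonds. Both are made in one operation by site-selective double O-methylation of the unprotected hexaol, at the two OH groups para to the acetyl groups.
- Hexaol ⇒ Ar–CH2–Ar' bond: an ortho-quinone methide from the Mannich base of 3-methylphloroacetophenone (ring A) is captured by 3-prenylphloroacetophenone (ring B).
- Ring B piece ⇒ phloroacetophenone + prenyl bromide (C-prenylation). Ring A piece ⇒ 2-methylphloroglucinol + Ac2O (Friedel–Crafts acylation).
- No ring is built. Both benzene rings are bought, each is finished in one step, then they are joined and methylated together.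

Assumption: the target SMILES holds no stereocentre and no E/Z-stereogenic double bond, so mallotojaponin B is achiral and the route has no configuration to set.

Step 1
Reactants: 1 2',4',6'-trihydroxyacetophenone (phloroacetophenone)
Product: 2 1-[2,4,6-trihydroxy-3-(3-methylbut-2-en-1-yl)phenyl]ethan-1-one (3-prenylphloroacetophenone)
Conditions: 1 (1.5 equiv), prenyl bromide (1.0 equiv), KOH (1.5 equiv), H2O, 0 °C to 23 °C, 3 h
Reagents that add atoms: prenyl bromide (1-bromo-3-methylbut-2-ene), SMILES CC(C)=CCBr
Why: Base-mediated C-alkylation of a phloroglucinolate, in which water hydrogen-bonds the phenoxide oxygens so that the soft allylic bromide is taken up at ring carbon, the excess of cheap 1 holds back a second prenylation, and no stereocentre is formed.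

Step 2
Reactants: 3 2-methylbenzene-1,3,5-triol (2-methylphloroglucinol)
Product: 4 1-(2,4,6-trihydroxy-3-methylphenyl)ethan-1-one (3-methylphloroacetophenone)
Conditions: Ac2O (1.05 equiv), BF3·OEt2 (as solvent), 80 °C, 2 h
Reagents that add atoms: acetic anhydride, SMILES CC(=O)OC(C)=O
Why: Friedel–Crafts acylation in which the two free ring positions of 3 are equivalent and the first acetyl group deactivates the ring, so a single mono-ketone forms and no stereocentre is created.

Step 3
Reactants: 4 1-(2,4,6-trihydroxy-3-methylphenyl)ethan-1-one; 2 1-[2,4,6-trihydroxy-3-(3-methylbut-2-en-1-yl)phenyl]ethan-1-one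
Product: 7 1-[3-[(3-acetyl-2,4,6-trihydroxy-5-methylphenyl)methyl]-2,4,6-trihydroxy-5-(3-methylbut-2-en-1-yl)phenyl]ethan-1-one (hexaol), via Mannich base 5 (not isolated), via ortho-quinone methide 6 (not isolated)
Conditions: 4, [CH2=NMe2]I (1.0 equiv), NaOAc (1.0 equiv), MeCN, 23 °C, 1 h; then 2 (1.2 equiv), 75 °C, 6 h
Reagents that add atoms: Eschenmoser's salt (N,N-dimethylmethyleneiminium iodide), SMILES C=[N+](C)C.[I-]
Why: A Mannich reaction at the only free ring carbon of 4 gives 5, which on heating in the acetate buffer eliminates dimethylamine to ortho-quinone methide 6, and the only free ring carbon of 2 adds to it in a Michael-type Friedel–Crafts alkylation and rearomatises, the stepwise order giving the cross product without any stereocentre.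

Step 4
Reactants: 7 1-[3-[(3-acetyl-2,4,6-trihydroxy-5-methylphenyl)methyl]-2,4,6-trihydroxy-5-(3-methylbut-2-en-1-yl)phenyl]ethan-1-one
Product: 10 mallotojaponin B, via ring A monomethyl ether 8 (not isolated), via ring B monomethyl ether 9 (not isolated)
Conditions: O-methyl-N,N'-diisopropylisourea (2.2 equiv), THF, 45 °C, 24 h, Ar
Reagents that add atoms: O-methyl-N,N'-diisopropylisourea, SMILES COC(=NC(C)C)NC(C)C
Why: Proposed new method: a proton-gated double methyl transfer that treats the two OH groups para to the acetyl groups as vinylogous carboxylic acids; only these two OH groups (pKa roughly 8, outside the O–H···O=C chelates) are acidic enough to protonate the neutral isourea (conjugate acid pKa roughly 10), each proton transfer gives a contact ion pair of aryloxide and O-methylisouronium that collapses by SN2 attack of the aryloxide oxygen on the hard O–CH3 carbon and releases inert N,N'-diisopropylurea, so base and methyl donor vanish together and no free base is left to ionise the four hydrogen-bonded OH groups, to C-methylate the rings or to scramble the methylene bridge, while addition of the aryloxide to the amidinium carbon is reversible because the aryloxide is the better leaving group; the closest known reaction type is the O-alkylisourea esterification of carboxylic acids near room temperature (simple phenols need more than 80 °C with this reagent), which has not been shown as a site-selective etherification of an unprotected acylphloroglucinol polyphenol; no stereocentre is formed.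

Compound list
1 | 2',4',6'-trihydroxyacetophenone (phloroacetophenone) | CC(=O)c1c(O)cc(O)cc1O | starting material
2 | 1-[2,4,6-trihydroxy-3-(3-methylbut-2-en-1-yl)phenyl]ethan-1-one | CC(=O)c1c(O)cc(O)c(CC=C(C)C)c1O | intermediate
3 | 2-methylbenzene-1,3,5-triol (2-methylphloroglucinol) | Cc1c(O)cc(O)cc1O | starting material
4 | 1-(2,4,6-trihydroxy-3-methylphenyl)ethan-1-one | CC(=O)c1c(O)cc(O)c(C)c1O | intermediate
5 | Mannich base, 1-[3-[(dimethylamino)methyl]-2,4,6-trihydroxy-5-methylphenyl]ethan-1-one (not isolated) | CC(=O)c1c(O)c(C)c(O)c(CN(C)C)c1O | intermediate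
6 | ortho-quinone methide, 4-acetyl-3,5-dihydroxy-2-methyl-6-methylidenecyclohexa-2,4-dien-1-one (not isolated) | C=C1C(=O)C(C)=C(O)C(C(C)=O)=C1O | intermediate
7 | hexaol, 1-[3-[(3-acetyl-2,4,6-trihydroxy-5-methylphenyl)methyl]-2,4,6-trihydroxy-5-(3-methylbut-2-en-1-yl)phenyl]ethan-1-one | CC(=O)c1c(O)c(C)c(O)c(Cc2c(O)c(CC=C(C)C)c(O)c(C(C)=O)c2O)c1O | intermediate
8 | ring A monomethyl ether, 1-[3-[(3-acetyl-2,4-dihydroxy-6-methoxy-5-methylphenyl)methyl]-2,4,6-trihydroxy-5-(3-methylbut-2-en-1-yl)phenyl]ethan-1-one (not isolated) | COc1c(C)c(O)c(C(C)=O)c(O)c1Cc1c(O)c(C(C)=O)c(O)c(CC=C(C)C)c1O | intermediate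
9 | ring B monomethyl ether, 1-[3-[(3-acetyl-2,4,6-trihydroxy-5-methylphenyl)methyl]-2,6-dihydroxy-4-methoxy-5-(3-methylbut-2-en-1-yl)phenyl]ethan-1-one (not isolated) | Cc1c(O)c(C(C)=O)c(O)c(Cc2c(O)c(C(C)=O)c(O)c(CC=C(C)C)c2OC)c1O | intermediate
10 | mallotojaponin B, 1-[3-[(3-acetyl-2,4-dihydroxy-6-methoxy-5-methylphenyl)methyl]-2,6-dihydroxy-4-methoxy-5-(3-methylbut-2-en-1-yl)phenyl]ethan-1-one (achiral) | COc1c(C)c(O)c(C(C)=O)c(O)c1Cc1c(O)c(C(C)=O)c(O)c(CC=C(C)C)c1OC | target

Total step count: 4
Longest linear sequence: 3 steps (1 → 2 → 7 → 10, or 3 → 4 → 7 → 10)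

The three steps most likely to fail

**Risk 1, step 4 (the proposed new step).**
- What can go wrong: the aryloxides are flanked on both sides and may attack the isouronium methyl group too slowly at 45 °C. The small excess of basic isourea may also begin to methylate a hydrogen-bonded OH or scramble the bridge.
- Fallback, known chemistry only: it sets out from 2 and 4 and moves the O-methylation to the monomers.
- Each triol is mono-methylated at the OH para to the acetyl group with Me2SO4 (1.0 equiv) and K2CO3 in acetone at 23 °C. This gives 1-[2,6-dihydroxy-4-methoxy-3-(3-methylbut-2-en-1-yl)phenyl]ethan-1-one F1 from 2 and 1-(2,6-dihydroxy-4-methoxy-3-methylphenyl)ethan-1-one F2 from 4.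
- F2 is aminomethylated with [CH2=NMe2]I in CH2Cl2 to the Mannich base 1-[3-[(dimethylamino)methyl]-2,6-dihydroxy-4-methoxy-5-methylphenyl]ethan-1-one F3.
- Heating F3 with F1 in toluene at 110 °C eliminates dimethylamine to the ortho-quinone methide 2-acetyl-3-hydroxy-5-methoxy-4-methyl-6-methylidenecyclohexa-2,4-dien-1-one F4. The free ring carbon of F1 captures it.
- The sequence comes back to the route at 10.

**Risk 2, step 3.**
- What can go wrong: 6 can attack 5 at the ipso carbon and expel the iminium ion. Warm amine can also reopen the methylene bridge. Both paths lead to ring A/ring A and ring B/ring B homodimers.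
- Fallback: it sets out from 4 and swaps the thermal amine precursor for an isolable, amine-free one.
- Compound 4, paraformaldehyde and p-toluenesulfinic acid (from p-TolSO2Na and HCO2H) in aqueous EtOH at 23 °C give the crystalline benzylic sulfone 1-[2,4,6-trihydroxy-3-methyl-5-[(4-methylbenzenesulfonyl)methyl]phenyl]ethan-1-one F5. It is purified free of 4.
- With NaHCO3 in MeCN–H2O at 23 °C and 2 present, F5 loses p-toluenesulfinate to give 6 without heat or amine. Compound 2 captures 6.
- The sequence comes back to the route at 7.

**Risk 3, step 1.**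
- What can go wrong: 1 has two free ring carbons and three OH groups, so bis-C-prenylation and O-prenylation may leave little 2.
- Fallback: it sets out from 5 (made from 4 as in step 3) and 1, and puts the prenyl group on after the union.
- Compound 5 is heated in MeCN at 75 °C with 1 (3 equiv). By way of 6 this gives the des-prenyl dimer 1-[3-[(3-acetyl-2,4,6-trihydroxyphenyl)methyl]-2,4,6-trihydroxy-5-methylphenyl]ethan-1-one F6, which has only one free ring carbon left.
- Prenyl bromide (1.0 equiv) and KOH in H2O at 0 °C then alkylate that carbon. Compound 2 is no longer needed.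
- The sequence comes back to the route at 7.

Further compounds
F1 | step 4 | 1-[2,6-dihydroxy-4-methoxy-3-(3-methylbut-2-en-1-yl)phenyl]ethan-1-one | CC(=O)c1c(O)cc(OC)c(CC=C(C)C)c1O
F2 | step 4 | 1-(2,6-dihydroxy-4-methoxy-3-methylphenyl)ethan-1-one | CC(=O)c1c(O)cc(OC)c(C)c1O
F3 | step 4 | 1-[3-[(dimethylamino)methyl]-2,6-dihydroxy-4-methoxy-5-methylphenyl]ethan-1-one | CC(=O)c1c(O)c(C)c(OC)c(CN(C)C)c1O
F4 | step 4 | 2-acetyl-3-hydroxy-5-methoxy-4-methyl-6-methylidenecyclohexa-2,4-dien-1-one | C=C1C(=O)C(C(C)=O)=C(O)C(C)=C1OC
F5 | step 3 | 1-[2,4,6-trihydroxy-3-methyl-5-[(4-methylbenzenesulfonyl)methyl]phenyl]ethan-1-one | CC(=O)c1c(O)c(C)c(O)c(CS(=O)(=O)c2ccc(C)cc2)c1O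
F6 | step 1 | 1-[3-[(3-acetyl-2,4,6-trihydroxyphenyl)methyl]-2,4,6-trihydroxy-5-methylphenyl]ethan-1-one | CC(=O)c1c(O)c(C)c(O)c(Cc2c(O)cc(O)c(C(C)=O)c2O)c1O
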